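The runs come from a simulation with made-up constants; scatter was added.

In the early minutes of the alder run G fell almost in a straight line, by 0.0667 min⁻¹ of its charge between 1.00 min and 2.50 min and by 0.0771 min⁻¹ from there to 6.00 min, the later slope being the steeper.

- alder: G 10 mM; J 21 mM; run made earlier
- flask: G 20 mM; J 21.0 mM; time 30 min; volume of the second phase over the first 1.0

alder run (percent of the G charged)

| time / min | X / % | G / % |
|---|---|---|
| 0.500 | 2 | 97 |
| 0.667 | 0 | 101 |
| 1.00 | 3 | 96 |
| 1.50 | 7 | 92 |
| 2.50 | 13 | 86 |
| 4.00 | 26 | 76 |
| 6.00 | 34 | 59 |

(standard deviation of a reading: 2 percentage points)

- in the second phase: J; everything else is in the first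
- charges count per volume of the first phase; a concentration in a rate is the amount of a species over the volume of its own phase; every rate counts per litre of the first phase
- the earlier runs hold the two phases in the same ratio of volumes as the flask asked about

* the X standing at 30 min, as a percentage of the G charged
* part of the G charged that has reacted at 30 min

I doubted that a straight line meant anything at a scatter of 2 percentage points, so I laid a first-order fall in G through the last reading of the alder run; it passes 80.3% at 2.50 min, where G read 86%, so I dropped it and took the passage of J between the phases as the likely rate-limiting step. Extending the line to the asked flask, with the same loss spread over twice the G, gave 103% of the charge at 30 min, more than the charge, and it spent nearly all of J. But I did not believe a supply that stays level while its source empties, so I let the rate follow the J left. Taking one J per G, the alder run had lost G worth 19.5% of the J charge by 6.00 min, which gives the drain constant of J 0.0362 min⁻¹, the pseudo-first-order fraction of the remaining J that goes per minute. By my estimate it left 33.8% of J at 30 min, and the J spent came to 69.6% of the G charge in the asked flask. My last doubt was X, which at 6.00 min read 7 points below the G lost, so I carried that reading's share of 82.9% and committed to 69.6% reacted and 57.7% of X.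

The forecast said 68% of X and 75% reacted, more than my reckoning on both, on this ground: "The near-linear shape favours a rate not much dependent on G, but J depletion slows the end".

The asked flask gave 48.7% of X and 77.7% reacted, with J down to 29.4% of its charge against my 33.8%.

    Z + X → E (k = 23.0 M⁻¹ min⁻¹)
    Z ⇌ J, rate k2*([Z] - [J]/K2) per volume of the first phase (partition coefficient = 0.460, kL = 0.0190 min⁻¹)
    G + X → Q (k = 1.30 M⁻¹ min⁻¹)
    G + Z → X (k = 150 M⁻¹ min⁻¹)

X in the asked flask was 62.7% of the reacted G, less than my 82.9%, and of the G charged Q stood at 22.7%, each Q counted as two, and E at 6.34%. Carried unchanged to the neighbour charged with 12 mM of G, the drain constant 0.0362 min⁻¹ gave the same estimate of 33.8% of J, and the J spent in that estimate came to 116% of that G charge, more than the charge; at 30.0 min that neighbour held J at 30.1% of its own charge, G at 3.9% and X at 60.5%.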